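Whatever else happens in these flasks, E lost stays countable, so I counted D against it and time dropped out. Over the last readings of the three runs, D per E lost, the overall selectivity, was 0.606.

| flask | E | X | remark | time | volume of the second phase over the first |
|---|---|---|---|---|---|
| blue | 0.23 M | 0.12 M | run made earlier |  |  |
| teal | 0.23 M | 0.18 M | run made earlier |  |  |
| violet | 0.46 M | 0.242 M | run made earlier |  |  |
| flask | 0.23 M | 0.242 M |  | 3.0 h | 1.0 |

| run | time / h | D / % | E / % |
|---|---|---|---|
| blue | 0.833 | 13 | 82 |
| blue | 1.00 | 13 | 81 |
| blue | 1.33 | 16 | 72 |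
| blue | 1.50 | 19 | 69 |
| blue | 2.00 | 22 | 70 |
| blue | 2.50 | 24 | 60 |
| teal | 0.833 | 18 | 74 |
| teal | 1.00 | 21 | 68 |
| teal | 1.33 | 22 | 63 |
| teal | 1.50 | 24 | 55 |
| teal | 2.00 | 29 | 47 |
| teal | 2.50 | 34 | 46 |
| violet | 0.833 | 12 | 78 |
| violet | 1.00 | 15 | 82 |
| violet | 1.33 | 19 | 71 |
| violet | 2.00 | 28 | 63 |
| violet | 2.50 | 25 | 57 |

(readings scatter by 2 percentage points)

- in the second phase: X; everything else is in the first
- charges count per volume of the first phase; a concentration in a rate is the amount of a species over the volume of its own phase; every rate counts per litre of the first phase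
- the numbers in the tables scatter by 2 percentage points (one standard deviation)
- the earlier runs hold the two phases in the same ratio of volumes as the flask asked about
- a reading or a percentage of D counts all its forms, free or not

1. time, not beyond 3.0 h, at which the flask holds most D
2. the amount of D, in percent of the E charged, at that time

My outer bracket for the flask ran from the 34 % of D at teal's last reading, since the flask has more X, to 60.6 %, the selectivity applied to the whole charge. To tighten it, I plotted E lost against [X] times time. A first-order fall fitted to teal gave 71.4 % lost by 3.0 h. A straight line through blue and teal, which overshoots a slowing curve, gave 79.8 %. Multiplied by the selectivity, these put D between 43.3 % and 48.3 %. With D higher at the last reading than at the one before in blue and in teal, I took the latest time as best.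

The forecast said 45 % at 3 h, from “D forming at about 0.63 of the E lost”, which is inside my bracket.

The flask gave 47.9 % at 3.00 h, also inside the bracket.

G + D → L (k = 0.0270 M⁻¹ s⁻¹); E + G → D (k = 0.0770 M⁻¹ s⁻¹); J ⇌ D, rate k3*(cs3 - [D]) while solid is left; crystals form when [D] > cs3 (solubility = 0.0570 M, k = 0.0140 s⁻¹); G ⇌ X, rate k4*([G] - [X]/K4) per volume of the first phase (partition coefficient = 0.920, kL = 1.50 × 10⁻⁴ s⁻¹); D ⇌ Q (K = 0.690, k = 7.40 × 10⁻⁴ s⁻¹) That figure counts J, which was 23.0 % of the charge at that time. With 24 % of E left, the selectivity gives 46.1 %. Left until 8.0 h, the same flask kept 12.3 % of its E, so the ratio gives 53.1 %, and the flask held 54.1 % of D.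

All runs are calculated with made-up constants; noise was put on by code.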